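**Plan** (core numbered as a naphthalene: C1 CHMe, C2 CH–O, C3=C4, C4a=C5, C6=O, C7=CMe2, C8H2, C8a quaternary C–Me; ring A = C1–C4, C4a, C8a; ring B = C4a–C8, C8a; the same numbers are used for the open-chain intermediates)
1. Retrosynthesis: C6=O comes from a carbinol, then both rings are opened at once. The diene C3=C4–C4a=C5 runs from ring A through fusion carbon C4a into ring B and lies next to quaternary C8a; this is the product pattern of an ene–yne–ene metathesis, so cutting C4a=C5 and C3=C4 gives an acyclic dienyne with a terminal alkyne C4a≡C4 on C8a.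
2. The dienyne is cut at the C2–O acyl bond (dienoic acid), at C5–C6 (vinyl to enal) and at C4a (alkyne from the carbonyl carbon of a γ-lactone made of O, C2, C1, C8a, C4a).
3. The lactone is cut at C8a–C8 (allylic bromide carrying C8, C7=CMe2, C6) and at C8a–CH3; its C1/C2 pair comes from crotylboration of 3-methylbut-2-enal.
4. Forward: the chain is joined open (bromide, lactone, two alkylations, alkyne, ester, vinyl carbinol), then ring B and ring A arise in this order in one metathesis cascade, and the C6 carbinol is oxidised last.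
5. Stereochemistry: C1 and C2 from catalyst-controlled anti crotylboration, C8a from alkylation of the lactone enolate anti to the C1 methyl, C6 of the acyl chain from (2S)-2-methylbutan-1-ol, both acyl alkenes E from a Horner–Wadsworth–Emmons reaction.

Key step: step 17

Remark on the chemistry: centres that are erased later (lactol carbons of 10 and 16, the C6 carbinol of 28–31) are carried as mixtures and left undefined in the SMILES.

**Step 1**
Reactants: 1 diethyl 2-(propan-2-ylidene)propanedioate
Product: 2 2-(propan-2-ylidene)propane-1,3-diol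
Conditions: i-Bu2AlH (4.4 equiv), CH2Cl2, −78 → 0 °C; aq. KNaC4H4O6 (potassium sodium tartrate)
Reagents that add atoms: none
Why: Reduction of both ester groups to allylic alcohols by i-Bu2AlH in a non-coordinating solvent should proceed by 1,2-hydride delivery, and the tetrasubstituted alkene hinders conjugate reduction.

**Step 2**
Reactants: 2 2-(propan-2-ylidene)propane-1,3-diol
Product: 3 2-(hydroxymethyl)-3-methylbut-2-en-1-yl 2,2-dimethylpropanoate
Conditions: pivaloyl chloride (1.0 equiv, slow addition), pyridine, CH2Cl2, −20 °C; unreacted diol recycled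
Reagents that add atoms: pivaloyl chloride, CC(C)(C)C(Cl)=O
Why: Mono-acylation of a symmetric diol with a bulky acid chloride should give mainly the monoester; the pivalate has no α-hydrogen and should survive the enolate of step 8.

**Step 3**
Reactants: 3 2-(hydroxymethyl)-3-methylbut-2-en-1-yl 2,2-dimethylpropanoate
Product: 4 2-(bromomethyl)-3-methylbut-2-en-1-yl 2,2-dimethylpropanoate
Conditions: CBr4, PPh3, CH2Cl2, 0 °C
Reagents that add atoms: carbon tetrabromide, BrC(Br)(Br)Br
Why: Appel reaction; the primary allylic alcohol is displaced by bromide under neutral conditions, and allylic transposition is blocked by the fully substituted alkene terminus.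

**Step 4**
Reactants: 5 3-methylbut-2-enal; 6 2-[(2E)-but-2-en-1-yl]-4,4,5,5-tetramethyl-1,3,2-dioxaborolane
Product: 7 (3R,4R)-3,6-dimethylhepta-1,5-dien-4-ol
Conditions: (R)-TRIP [(R)-3,3'-bis(2,4,6-triisopropylphenyl)-1,1'-binaphthyl-2,2'-diyl hydrogen phosphate] (5 mol %), toluene, −30 °C; aqueous work-up
Reagents that add atoms: none
Why: Chiral phosphoric acid-catalysed crotylboration through a closed chair (Zimmerman–Traxler type) transition state; the E-crotyl geometry sets the anti relation of C1 and C2, and the (R)-catalyst should direct addition to the re face of the aldehyde, which sets the absolute configuration of both centres.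

**Step 5**
Reactants: 7 (3R,4R)-3,6-dimethylhepta-1,5-dien-4-ol
Product: 9 (3R,4R)-3,6-dimethylhept-5-ene-1,4-diol, via B-alkyl-9-BBN borinate 8 (not isolated)
Conditions: 9-BBN (2.3 equiv), THF, 0 °C → rt; then aq. NaOH, H2O2, 0 °C
Reagents that add atoms: hydrogen peroxide, OO
Why: Hydroboration–oxidation; 9-BBN should react with the monosubstituted vinyl group far faster than with the trisubstituted alkene and place boron at the terminal carbon; no stereocentre is formed.

**Step 6**
Reactants: 9 (3R,4R)-3,6-dimethylhept-5-ene-1,4-diol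
Product: 11 (4R,5R)-4-methyl-5-(2-methylprop-1-en-1-yl)oxolan-2-one, via lactol 10 (not isolated)
Conditions: TEMPO (0.2 equiv), PhI(OAc)2 (2.5 equiv), CH2Cl2, rt
Reagents that add atoms: none
Why: Oxidative lactonisation of a 1,4-diol; the oxoammonium oxidant is selective for the primary alcohol, the hydroxy aldehyde closes to the lactol and this is oxidised on to the γ-lactone, in which the C1 methyl and the C2 alkenyl group are trans.

**Step 7**
Reactants: 11 (4R,5R)-4-methyl-5-(2-methylprop-1-en-1-yl)oxolan-2-one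
Product: 13 (3R,4R,5R)-3,4-dimethyl-5-(2-methylprop-1-en-1-yl)oxolan-2-one, via lithium enolate 12 (not isolated)
Conditions: LiN(i-Pr)2 (1.05 equiv), THF, −78 °C; then MeI, −78 → −40 °C
Reagents that add atoms: iodomethane, CI
Why: Lactone enolate alkylation; methyl iodide should enter anti to the neighbouring C1 methyl, but the configuration at C8a is of no consequence here because the centre is made planar again in step 8.

**Step 8**
Reactants: 13 (3R,4R,5R)-3,4-dimethyl-5-(2-methylprop-1-en-1-yl)oxolan-2-one; 4 2-(bromomethyl)-3-methylbut-2-en-1-yl 2,2-dimethylpropanoate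
Product: 15 {2-[((3R,4R,5S)-3,4-dimethyl-5-(2-methylprop-1-en-1-yl)-2-oxooxolan-3-yl)methyl]-3-methylbut-2-en-1-yl} 2,2-dimethylpropanoate, via lithium enolate 14 (not isolated)
Conditions: LiN(i-Pr)2 (1.2 equiv), THF/DMPU, −78 °C; then 4 (1.5 equiv), −78 → −20 °C
Reagents that add atoms: none
Why: Alkylation of the tetrasubstituted lactone enolate with a primary allylic bromide; the electrophile should approach anti to the adjacent C1 methyl (1,2-induction in five-membered lactone enolates), so C8 ends up trans and the C8a methyl cis to the C1 methyl, which sets the quaternary centre C8a.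

**Step 9**
Reactants: 15 {2-[((3R,4R,5S)-3,4-dimethyl-5-(2-methylprop-1-en-1-yl)-2-oxooxolan-3-yl)methyl]-3-methylbut-2-en-1-yl} 2,2-dimethylpropanoate
Product: 16 (3R,4R,5S)-3-[2-(hydroxymethyl)-3-methylbut-2-en-1-yl]-3,4-dimethyl-5-(2-methylprop-1-en-1-yl)oxolan-2-ol
Conditions: i-Bu2AlH (3.5 equiv), CH2Cl2, −78 °C; aq. KNaC4H4O6
Reagents that add atoms: none
Why: Partial reduction of a γ-lactone to the lactol with i-Bu2AlH at −78 °C is standard, and the same reagent should cleave the pivalate reductively in the same operation.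

**Step 10**
Reactants: 16 (3R,4R,5S)-3-[2-(hydroxymethyl)-3-methylbut-2-en-1-yl]-3,4-dimethyl-5-(2-methylprop-1-en-1-yl)oxolan-2-ol
Product: 18 (4R,5R,6S)-4-ethynyl-4,5,8-trimethyl-2-(propan-2-ylidene)non-7-ene-1,6-diol, via open-chain hydroxy aldehyde 17 (not isolated)
Conditions: dimethyl (1-diazo-2-oxopropyl)phosphonate (2 equiv), K2CO3 (3 equiv), MeOH, 0 °C → rt
Reagents that add atoms: dimethyl (1-diazo-2-oxopropyl)phosphonate, CC(=O)C(=[N+]=[N-])P(=O)(OC)OC
Why: Ohira–Bestmann (Seyferth–Gilbert) homologation of the ring-opened lactol; addition of the diazomethylphosphonate anion, loss of phosphate and N2 and a 1,2-hydrogen shift should give the terminal alkyne, and C8a, being quaternary, cannot epimerise.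

**Step 11**
Reactants: 18 (4R,5R,6S)-4-ethynyl-4,5,8-trimethyl-2-(propan-2-ylidene)non-7-ene-1,6-diol
Product: 19 (4R,5R,6S)-4-ethynyl-6-hydroxy-4,5,8-trimethyl-2-(propan-2-ylidene)non-7-enal
Conditions: TEMPO (0.1 equiv), PhI(OAc)2 (1.1 equiv), CH2Cl2, 0 °C → rt
Reagents that add atoms: none
Why: TEMPO/PhI(OAc)2 oxidation is strongly selective for the primary allylic alcohol over the hindered secondary C2 carbinol and stops at the aldehyde.

**Step 12**
Reactants: 20 (2S)-2-methylbutan-1-ol
Product: 21 (2S)-2-methylbutanal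
Conditions: TEMPO (1 mol %), KBr (10 mol %), NaOCl (1.1 equiv), NaHCO3 buffer, CH2Cl2/H2O, 0 °C; dried solution used at once
Reagents that add atoms: none
Why: Anelli oxidation under buffered two-phase conditions stops at the aldehyde and is mild enough to keep the α-stereocentre.

**Step 13**
Reactants: 21 (2S)-2-methylbutanal; 22 ethyl (2E)-4-(diethoxyphosphoryl)but-2-enoate
Product: 24 ethyl (2E,4E,6S)-6-methylocta-2,4-dienoate, via lithiated phosphonate 23 (not isolated)
Conditions: LiN(SiMe3)2, THF, −78 °C; then 21, −78 → 0 °C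
Reagents that add atoms: none
Why: Vinylogous Horner–Wadsworth–Emmons olefination; the stabilised anion should form the new alkene E and keep the existing one E, and the low temperature limits epimerisation of the aldehyde.

**Step 14**
Reactants: 24 ethyl (2E,4E,6S)-6-methylocta-2,4-dienoate
Product: 25 (2E,4E,6S)-6-methylocta-2,4-dienoic acid
Conditions: LiOH, THF/MeOH/H2O, rt; then aq. HCl to pH 3
Reagents that add atoms: lithium hydroxide, [Li+].[OH-]
Why: Ester saponification; the stereocentre is remote from the carbonyl group and should not epimerise under these conditions.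

**Step 15**
Reactants: 19 (4R,5R,6S)-4-ethynyl-6-hydroxy-4,5,8-trimethyl-2-(propan-2-ylidene)non-7-enal; 25 (2E,4E,6S)-6-methylocta-2,4-dienoic acid
Product: 27 (4S,5R,6R)-6-ethynyl-8-formyl-2,5,6,9-tetramethyldeca-2,8-dien-4-yl (2E,4E,6S)-6-methylocta-2,4-dienoate, via mixed anhydride 26 (not isolated)
Conditions: 25, 2,4,6-trichlorobenzoyl chloride, Et3N, THF, rt; then 19, DMAP, toluene, rt → 40 °C
Reagents that add atoms: none
Why: Yamaguchi esterification; DMAP-mediated acyl transfer from the mixed anhydride to the hindered secondary alcohol forms the acyl–oxygen bond, so C2 keeps its configuration, and the aldehyde and alkyne are inert.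

**Step 16**
Reactants: 27 (4S,5R,6R)-6-ethynyl-8-formyl-2,5,6,9-tetramethyldeca-2,8-dien-4-yl (2E,4E,6S)-6-methylocta-2,4-dienoate
Product: 28 (4S,5R,6R)-6-ethynyl-8-(1-hydroxyprop-2-en-1-yl)-2,5,6,9-tetramethyldeca-2,8-dien-4-yl (2E,4E,6S)-6-methylocta-2,4-dienoate
Conditions: CH2=CHMgBr (1.3 equiv), THF, −78 °C; then pH 7 buffer
Reagents that add atoms: vinylmagnesium bromide, C=C[Mg]Br
Why: Grignard 1,2-addition to the aldehyde, which at −78 °C is far more electrophilic than the dienoate ester; the fully substituted β-carbon of the enal rules out conjugate addition, and the new C6 carbinol forms as both epimers, which is of no consequence because step 18 removes the centre.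

**Step 17**
Reactants: 28 (4S,5R,6R)-6-ethynyl-8-(1-hydroxyprop-2-en-1-yl)-2,5,6,9-tetramethyldeca-2,8-dien-4-yl (2E,4E,6S)-6-methylocta-2,4-dienoate
Product: 31 (1R,2S,8aR)-6-hydroxy-1,8a-dimethyl-7-(propan-2-ylidene)-1,2,6,7,8,8a-hexahydronaphthalen-2-yl (2E,4E,6S)-6-methylocta-2,4-dienoate, via C5 ruthenium alkylidene 29 (not isolated), via ring-B ruthenium vinylcarbene 30 (not isolated)
Conditions: second-generation Grubbs catalyst [RuCl2(=CHPh)(H2IMes)(PCy3)] (10 mol %), toluene (0.005 M), 80 °C, Ar
Reagents that add atoms: none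
Why: The catalyst should load onto the only monosubstituted alkene (the C5 vinyl group) to give 29, which adds to the terminal alkyne C4a≡C4 by [2+2] cycloaddition and ring opening so that C5 bonds to C4a, ring B closes and the metal moves to C4 in the conjugated vinylcarbene 30; this carbene then undergoes ring-closing metathesis with the isobutenyl alkene, which forms the C3=C4 bond, closes ring A and releases the CMe2 terminus as 2-methylpropene. The closest known reaction type is the tandem ene–yne–ene (dienyne) ring-closing metathesis of substrates in which a quaternary propargylic carbon carries both alkene tethers. Ring B closes in the exo mode of enyne metathesis (six-membered ring holding one alkyne carbon), and ring A by alkene–alkylidene ring-closing metathesis to a six-membered ring whose cis C3=C4 geometry is fixed by the ring. No stereocentre is formed: C1, C2 and C8a are set before and are not touched by the metal, and the C6 epimers converge in step 18. The step needs the right order of events, since initiation at the ring-A alkene would close a five-membered ring first and end in a 5–7 skeleton; the trisubstituted isobutenyl terminus (from 3-methylbut-2-enal) is slow to initiate but still able to terminate, the alkyne on a quaternary carbon is too hindered for intermolecular attack, and the tetrasubstituted isopropylidene and the electron-poor dienoate should stay spectators.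

**Step 18**
Reactants: 31 (1R,2S,8aR)-6-hydroxy-1,8a-dimethyl-7-(propan-2-ylidene)-1,2,6,7,8,8a-hexahydronaphthalen-2-yl (2E,4E,6S)-6-methylocta-2,4-dienoate
Product: 32 (1R,2S,8aR)-1,8a-dimethyl-6-oxo-7-(propan-2-ylidene)-1,2,6,7,8,8a-hexahydronaphthalen-2-yl (2E,4E,6S)-6-methylocta-2,4-dienoate
Conditions: activated MnO2 (20 equiv), CH2Cl2, rt
Reagents that add atoms: none
Why: Allylic oxidation with MnO2; the doubly allylic C6 carbinol should be oxidised to the cross-conjugated dienone from either epimer, while the ester, the alkenes and all stereocentres are untouched.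

**Compound list**
1 | diethyl 2-(propan-2-ylidene)propanedioate | CCOC(=O)C(=C(C)C)C(=O)OCC | starting material
2 | 2-(propan-2-ylidene)propane-1,3-diol | CC(C)=C(CO)CO | intermediate
3 | 2-(hydroxymethyl)-3-methylbut-2-en-1-yl 2,2-dimethylpropanoate | CC(C)=C(CO)COC(=O)C(C)(C)C | intermediate
4 | 2-(bromomethyl)-3-methylbut-2-en-1-yl 2,2-dimethylpropanoate | CC(C)=C(CBr)COC(=O)C(C)(C)C | intermediate
5 | 3-methylbut-2-enal | CC(C)=CC=O | starting material
6 | 2-[(2E)-but-2-en-1-yl]-4,4,5,5-tetramethyl-1,3,2-dioxaborolane | C/C=C/CB1OC(C)(C)C(C)(C)O1 | starting material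
7 | (3R,4R)-3,6-dimethylhepta-1,5-dien-4-ol | O[C@@H](C=C(C)C)[C@H](C)C=C | intermediate
8 | 9-{(3R,4R)-4-[(9-borabicyclo[3.3.1]nonan-9-yl)oxy]-3,6-dimethylhept-5-en-1-yl}-9-borabicyclo[3.3.1]nonane | C1CCC2CCCC1B2O[C@@H](C=C(C)C)[C@H](C)CCB1C2CCCC1CCC2 | intermediate
9 | (3R,4R)-3,6-dimethylhept-5-ene-1,4-diol | O[C@@H](C=C(C)C)[C@H](C)CCO | intermediate
10 | (4R,5R)-4-methyl-5-(2-methylprop-1-en-1-yl)oxolan-2-ol | OC1O[C@@H](C=C(C)C)[C@H](C)C1 | intermediate
11 | (4R,5R)-4-methyl-5-(2-methylprop-1-en-1-yl)oxolan-2-one | O=C1O[C@@H](C=C(C)C)[C@H](C)C1 | intermediate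
12 | lithium (4R,5R)-4-methyl-5-(2-methylprop-1-en-1-yl)-4,5-dihydrofuran-2-olate | [Li]OC=1O[C@@H](C=C(C)C)[C@H](C)C=1 | intermediate
13 | (3R,4R,5R)-3,4-dimethyl-5-(2-methylprop-1-en-1-yl)oxolan-2-one | O=C1O[C@@H](C=C(C)C)[C@H](C)[C@H]1C | intermediate
14 | lithium (4R,5S)-3,4-dimethyl-5-(2-methylprop-1-en-1-yl)-4,5-dihydrofuran-2-olate | [Li]OC=1O[C@@H](C=C(C)C)[C@H](C)C=1C | intermediate
15 | {2-[((3R,4R,5S)-3,4-dimethyl-5-(2-methylprop-1-en-1-yl)-2-oxooxolan-3-yl)methyl]-3-methylbut-2-en-1-yl} 2,2-dimethylpropanoate | O=C1O[C@@H](C=C(C)C)[C@H](C)[C@@]1(C)CC(COC(=O)C(C)(C)C)=C(C)C | intermediate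
16 | (3R,4R,5S)-3-[2-(hydroxymethyl)-3-methylbut-2-en-1-yl]-3,4-dimethyl-5-(2-methylprop-1-en-1-yl)oxolan-2-ol | OC1O[C@@H](C=C(C)C)[C@H](C)[C@@]1(C)CC(CO)=C(C)C | intermediate
17 | (2R,3R,4S)-4-hydroxy-2-[2-(hydroxymethyl)-3-methylbut-2-en-1-yl]-2,3,6-trimethylhept-5-enal | O[C@@H](C=C(C)C)[C@H](C)[C@@](C=O)(C)CC(CO)=C(C)C | intermediate
18 | (4R,5R,6S)-4-ethynyl-4,5,8-trimethyl-2-(propan-2-ylidene)non-7-ene-1,6-diol | O[C@@H](C=C(C)C)[C@H](C)[C@@](C#C)(C)CC(CO)=C(C)C | intermediate
19 | (4R,5R,6S)-4-ethynyl-6-hydroxy-4,5,8-trimethyl-2-(propan-2-ylidene)non-7-enal | O[C@@H](C=C(C)C)[C@H](C)[C@@](C#C)(C)CC(C=O)=C(C)C | intermediate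
20 | (2S)-2-methylbutan-1-ol | CC[C@H](C)CO | starting material
21 | (2S)-2-methylbutanal | CC[C@H](C)C=O | intermediate
22 | ethyl (2E)-4-(diethoxyphosphoryl)but-2-enoate | CCOC(=O)/C=C/CP(=O)(OCC)OCC | starting material
23 | lithium salt of ethyl (2E)-4-(diethoxyphosphoryl)but-2-enoate (C4 carbanion) | [Li+].CCOC(=O)/C=C/[CH-]P(=O)(OCC)OCC | intermediate
24 | ethyl (2E,4E,6S)-6-methylocta-2,4-dienoate | CC[C@H](C)/C=C/C=C/C(=O)OCC | intermediate
25 | (2E,4E,6S)-6-methylocta-2,4-dienoic acid | CC[C@H](C)/C=C/C=C/C(=O)O | intermediate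
26 | (2E,4E,6S)-6-methylocta-2,4-dienoic 2,4,6-trichlorobenzoic anhydride | CC[C@H](C)/C=C/C=C/C(=O)OC(=O)c1c(Cl)cc(Cl)cc1Cl | intermediate
27 | (4S,5R,6R)-6-ethynyl-8-formyl-2,5,6,9-tetramethyldeca-2,8-dien-4-yl (2E,4E,6S)-6-methylocta-2,4-dienoate | CC[C@H](C)/C=C/C=C/C(=O)O[C@@H](C=C(C)C)[C@H](C)[C@@](C#C)(C)CC(C=O)=C(C)C | intermediate
28 | (4S,5R,6R)-6-ethynyl-8-(1-hydroxyprop-2-en-1-yl)-2,5,6,9-tetramethyldeca-2,8-dien-4-yl (2E,4E,6S)-6-methylocta-2,4-dienoate | CC[C@H](C)/C=C/C=C/C(=O)O[C@@H](C=C(C)C)[C@H](C)[C@@](C#C)(C)CC(C(O)C=C)=C(C)C | intermediate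
29 | C5 ruthenium alkylidene of 28, [RuCl2(H2IMes)(=CH–R)] with the vinyl CH2 of 28 replaced by the metal | CC[C@H](C)/C=C/C=C/C(=O)O[C@@H](C=C(C)C)[C@H](C)[C@@](C#C)(C)CC(C(O)C=[Ru](Cl)(Cl)=C1N(c2c(C)cc(C)cc2C)CCN1c1c(C)cc(C)cc1C)=C(C)C | intermediate
30 | ring-B ruthenium vinylcarbene, [RuCl2(H2IMes)(=CH–R)] with ring B closed and the metal on C4 | CC[C@H](C)/C=C/C=C/C(=O)O[C@@H](C=C(C)C)[C@H](C)[C@@]1(C)CC(=C(C)C)C(O)C=C1C=[Ru](Cl)(Cl)=C1N(c2c(C)cc(C)cc2C)CCN1c1c(C)cc(C)cc1C | intermediate
31 | (1R,2S,8aR)-6-hydroxy-1,8a-dimethyl-7-(propan-2-ylidene)-1,2,6,7,8,8a-hexahydronaphthalen-2-yl (2E,4E,6S)-6-methylocta-2,4-dienoate | CC[C@H](C)/C=C/C=C/C(=O)O[C@H]1C=CC2=CC(O)C(=C(C)C)C[C@]2(C)[C@H]1C | intermediate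
32 | (1R,2S,8aR)-1,8a-dimethyl-6-oxo-7-(propan-2-ylidene)-1,2,6,7,8,8a-hexahydronaphthalen-2-yl (2E,4E,6S)-6-methylocta-2,4-dienoate | CC[C@H](C)/C=C/C=C/C(=O)O[C@H]1C=CC2=CC(=O)C(=C(C)C)C[C@]2(C)[C@H]1C | target

**Step count**
Total step count: 18. Longest linear sequence: 12 steps (steps 4–11, then 15–18, from 3-methylbut-2-enal 5).

**Steps most likely to fail**

Step 17. What may go wrong: the catalyst may start at the wrong alkene or the hydroxy-bearing alkylidene may decay before it cyclises; the sequence may stall after the first ring closure and oligomerise; ruthenium hydrides may move double bonds. Fallback: the two ring closures are separated. Setting out from 28, enyne ring-closing metathesis under ethylene (1 atm) with second-generation Hoveyda–Grubbs catalyst [RuCl2(=CH-2-(i-PrO)C6H4)(H2IMes)] in CH2Cl2 at 40 °C should give the isolable ring-B triene (4S,5R)-5-[(1R)-2-ethenyl-4-hydroxy-1-methyl-5-(propan-2-ylidene)cyclohex-2-en-1-yl]-2-methylhex-2-en-4-yl (2E,4E,6S)-6-methylocta-2,4-dienoate F1, in which ethylene has capped C4 as a vinyl group and keeps the methylidene carbene as the initiating species. F1 is then closed by ordinary diene ring-closing metathesis of its terminal 1,3-diene onto the isobutenyl group (same catalyst, toluene, 80 °C, Ar), which comes back to the route at 31.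

Step 10. What may go wrong: the lactol next to the quaternary carbon may open only reluctantly, so the hindered aldehyde is consumed slowly and base-induced decomposition competes. Fallback: a two-stage Wittig homologation. Setting out from 16, chloromethylenation with Ph3P=CHCl (from (chloromethyl)triphenylphosphonium chloride and NaN(SiMe3)2, excess, THF, 0 °C → rt) should give (4R,5R,6S)-4-(2-chloroethenyl)-4,5,8-trimethyl-2-(propan-2-ylidene)non-7-ene-1,6-diol F2 as an E/Z mixture, and dehydrochlorination with excess n-BuLi (THF, −78 → 0 °C) comes back to the route at 18.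

Step 16. What may go wrong: loss of chemoselectivity, that is attack of the organomagnesium reagent on the dienoate or deprotonation of the alkyne C–H in place of addition to the hindered aldehyde. Fallback: the polar Grignard addition is replaced by a Nozaki–Hiyama–Kishi coupling. Setting out from 27, vinyl iodide, CrCl2 and catalytic NiCl2 in DMF/THF at rt transfer the vinyl group through an organochromium species that adds to aldehydes only, and the sequence comes back to the route at 28; this fallback forms no new compound (F0).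

**Further compounds**
F1 | step 17 | (4S,5R)-5-[(1R)-2-ethenyl-4-hydroxy-1-methyl-5-(propan-2-ylidene)cyclohex-2-en-1-yl]-2-methylhex-2-en-4-yl (2E,4E,6S)-6-methylocta-2,4-dienoate | CC[C@H](C)/C=C/C=C/C(=O)O[C@@H](C=C(C)C)[C@H](C)[C@@]1(C)CC(=C(C)C)C(O)C=C1C=C
F2 | step 10 | (4R,5R,6S)-4-(2-chloroethenyl)-4,5,8-trimethyl-2-(propan-2-ylidene)non-7-ene-1,6-diol | O[C@@H](C=C(C)C)[C@H](C)[C@@](C=CCl)(C)CC(CO)=C(C)C
F0 | step 16 | none | none
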